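## Retrosynthetic overview

1. Target 14 ⇐ hydrogenolysis of its bis(benzyl) ether 13. The three benzene rings are bought; ring C (O1–C2–C3–C4–C4a–C8a) is the only ring made.
2. C2 and C3, the two stereocentres of ring C, ⇐ one syn H–B addition across C2=C3 of the achiral 2-aryl-4H-chromene 11 (B to C3, H to C2 on the same face, so aryl and OH end up trans; a chiral borane fixes 2R,3S).
3. Ring C, bonds C4–C3 and O1–C2, ⇐ [4+2] of the ring-A o-quinone methide (methide carbon = C4, peri to the C5 phenethyl chain) with the enamine of the B-ring acetophenone, then loss of the amine. This joins the two halves and closes the ring in one step.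
4. The o-quinone methide ⇐ a 2-hydroxybenzyl alcohol made from an orsellinate ester, whose carboxyl carbon becomes C4. This fixes the ring fusion at C4a, which a Friedel–Crafts approach could not guarantee.
5. The C5 bibenzyl chain ⇐ lateral alkylation of the orsellinate methyl group. Order: bibenzyl, ring C (step 5), stereocentres (step 6), deprotection.

Key step: step 5

Assumption 1: methyl 2-hydroxy-4-methoxy-6-methylbenzoate (1) is taken as purchasable; it is otherwise one selective 4-O-methylation away from methyl orsellinate.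

Assumption 2: in step 6 the face selectivity of the (+)-α-pinene-derived isopinocampheylborane is taken to follow that established for 1-arylcycloalkenes (carbinol carbon formed as S), which here corresponds to (2R,3S).

## Route

Step 1
Reactants: 1 methyl 2-hydroxy-4-methoxy-6-methylbenzoate; 2 1-(benzyloxy)-3-(bromomethyl)benzene
Product: 4 methyl 2-{2-[3-(benzyloxy)phenyl]ethyl}-6-hydroxy-4-methoxybenzoate, via dilithio dianion 3 (not isolated)
Conditions: LDA (2.3 equiv), THF, −78 °C; then 2, −78 → −20 °C; 1 M HCl
Reagents that add atoms: none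
Why: Lateral lithiation of the o-toluate gives the phenoxide/benzylic dianion 3, whose carbanion is alkylated by the benzylic bromide in an SN2 reaction, while the lithium phenoxide lowers the electrophilicity of the ester and so holds back self-condensation; no stereocentre is formed.

Step 2
Reactants: 4 methyl 2-{2-[3-(benzyloxy)phenyl]ethyl}-6-hydroxy-4-methoxybenzoate
Product: 5 3-{2-[3-(benzyloxy)phenyl]ethyl}-2-(hydroxymethyl)-5-methoxyphenol
Conditions: LiAlH4, THF, 0 °C → rt; aq. Rochelle salt (neutral work-up)
Reagents that add atoms: none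
Why: Hydride reduction of the salicylate ester to the 2-hydroxybenzyl alcohol, kept cold and worked up without acid so that neither aluminate-assisted over-reduction nor premature quinone methide formation should intervene; the benzyl ether is inert.

Step 3
Reactants: 6 1-(4-hydroxy-3,5-dimethoxyphenyl)ethan-1-one (acetosyringone)
Product: 7 1-[4-(benzyloxy)-3,5-dimethoxyphenyl]ethan-1-one
Conditions: BnBr, K2CO3, DMF, 60 °C
Reagents that add atoms: benzyl bromide BrCc1ccccc1
Why: Williamson etherification of the phenoxide, which protects the phenol whose free form would make C2 of the later chroman labile.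

Step 4
Reactants: 7 1-[4-(benzyloxy)-3,5-dimethoxyphenyl]ethan-1-one
Product: 8 4-{1-[4-(benzyloxy)-3,5-dimethoxyphenyl]ethenyl}morpholine
Conditions: morpholine (6 equiv), TiCl4 (0.6 equiv), toluene, 0 °C → rt; filtered and used crude
Reagents that add atoms: morpholine C1COCCN1
Why: TiCl4-mediated enamine condensation of an aryl methyl ketone, in which the titanium takes up the water and gives the α-morpholinostyrene, whose only possible enamine double bond is the terminal one.

Step 5
Reactants: 5 3-{2-[3-(benzyloxy)phenyl]ethyl}-2-(hydroxymethyl)-5-methoxyphenol; 8 4-{1-[4-(benzyloxy)-3,5-dimethoxyphenyl]ethenyl}morpholine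
Product: 11 2-[4-(benzyloxy)-3,5-dimethoxyphenyl]-5-{2-[3-(benzyloxy)phenyl]ethyl}-7-methoxy-4H-chromene, via o-quinone methide 9 (not isolated), via aminal 10 (not isolated)
Conditions: 8 (2.2 equiv), 4 Å MS, toluene, 110 °C; then AcOH (2 equiv), 60 °C; inert atmosphere, basic alumina
Reagents that add atoms: none
Why: Heating dehydrates the electron-rich 2-hydroxybenzyl alcohol 5 to the o-quinone methide 9, the enamine β-carbon of 8 adds to the methide carbon (C4) and the phenoxide oxygen collapses onto the iminium carbon (C2), a polar inverse-electron-demand oxa-[4+2] that gives the N,O-ketal 10, and acetic acid then ionises 10 at C2 with loss of morpholine and of H-3 to give the 4H-chromene 11. The closest known reactions are the condensations of o-quinone methides, generated from 2-hydroxybenzyl alcohols or phenolic Mannich bases, with enamines such as α-morpholinostyrenes, which give 2-aminochromans and from them 2-aryl-4H-chromenes. Ring C is closed in a six-membered [4+2] mode that forms C4–C3 and O1–C2 in the same operation and joins the two halves of the target. The only stereocentre formed, C2 of 10, is uncontrolled and is erased in the elimination, so 11 is achiral and planar across C2=C3; this is intended, because it leaves C2 and C3 to be set together by one syn addition in step 6. The step needs regioselectivity in the cycloaddition, which the matched polarisation of the partners secures (electrophilic methide carbon to the nucleophilic CH2 of the enamine, oxygen to the aryl- and nitrogen-bearing carbon), and site selectivity on ring A, which is secured because C4 is already bonded to C4a as the former ester carbon, so that fusion next to the C5 phenethyl chain cannot drift to C6 or C8. Neutral thermal generation of 9 and the high nucleophilicity and excess of 8 are chosen to outrun self-condensation of 9 and its acid-promoted Friedel–Crafts capture by the pendant benzyloxyphenyl ring.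

Step 6
Reactants: 11 2-[4-(benzyloxy)-3,5-dimethoxyphenyl]-5-{2-[3-(benzyloxy)phenyl]ethyl}-7-methoxy-4H-chromene
Product: 13 (2R,3S)-2-[4-(benzyloxy)-3,5-dimethoxyphenyl]-5-{2-[3-(benzyloxy)phenyl]ethyl}-7-methoxy-3,4-dihydro-2H-chromen-3-ol, via alkylborane 12 (not isolated)
Conditions: isopinocampheylborane from (+)-α-pinene (1.3 equiv, solution freed beforehand from its TMEDA adduct), THF, −25 °C; then 3 M NaOH, 30% H2O2, 0 °C → rt
Reagents that add atoms: hydrogen peroxide OO (the C3 oxygen); isopinocampheylborane C[C@H]1[C@H](B)C[C@@H]2C[C@H]1C2(C)C (its boron and terpene group are in 12 only, its hydrogen stays in 13)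
Why: Asymmetric hydroboration–oxidation, resting on the hydroboration of flav-2-enes to 2,3-trans-flavan-3-ols and on the isopinocampheylborane hydroboration of 1-arylcycloalkenes to trans-2-arylcycloalkanols: the four-centre syn addition puts boron on C3 (the enol ether carbon remote from O1 and the aryl group) and hydrogen on C2 from the same face, so aryl and boron are trans, the chiral borane selects the face that should make C3 the (S)-carbinol carbon and hence give (2R,3S), and alkaline peroxide replaces boron by OH with retention.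

Step 7
Reactants: 13 (2R,3S)-2-[4-(benzyloxy)-3,5-dimethoxyphenyl]-5-{2-[3-(benzyloxy)phenyl]ethyl}-7-methoxy-3,4-dihydro-2H-chromen-3-ol
Product: 14 (2R,3S)-2-(4-hydroxy-3,5-dimethoxyphenyl)-5-[2-(3-hydroxyphenyl)ethyl]-7-methoxy-3,4-dihydro-2H-chromen-3-ol
Conditions: H2 (1 atm), Pd(OH)2/C, THF/MeOH, rt
Reagents that add atoms: none
Why: Hydrogenolysis of the two primary aryl benzyl ethers under neutral conditions, where the hindered secondary C2–O1 bond of the ring should react far more slowly (as in the debenzylation of catechin benzyl ethers) and the absence of acid or base should keep C2, now para to a free phenol, from epimerising through a p-quinone methide.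

## Compound list

1 | methyl 2-hydroxy-4-methoxy-6-methylbenzoate | COC(=O)c1c(C)cc(OC)cc1O | starting material
2 | 1-(benzyloxy)-3-(bromomethyl)benzene | BrCc1cccc(OCc2ccccc2)c1 | starting material
3 | dilithio dianion of 1 (lithium phenoxide, benzylic carbanion) | [Li+].[Li+].COC(=O)c1c([CH2-])cc(OC)cc1[O-] | intermediate (not isolated)
4 | methyl 2-{2-[3-(benzyloxy)phenyl]ethyl}-6-hydroxy-4-methoxybenzoate | COC(=O)c1c(CCc2cccc(OCc3ccccc3)c2)cc(OC)cc1O | intermediate
5 | 3-{2-[3-(benzyloxy)phenyl]ethyl}-2-(hydroxymethyl)-5-methoxyphenol | OCc1c(CCc2cccc(OCc3ccccc3)c2)cc(OC)cc1O | intermediate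
6 | 1-(4-hydroxy-3,5-dimethoxyphenyl)ethan-1-one (acetosyringone) | CC(=O)c1cc(OC)c(O)c(OC)c1 | starting material
7 | 1-[4-(benzyloxy)-3,5-dimethoxyphenyl]ethan-1-one | CC(=O)c1cc(OC)c(OCc2ccccc2)c(OC)c1 | intermediate
8 | 4-{1-[4-(benzyloxy)-3,5-dimethoxyphenyl]ethenyl}morpholine | C=C(N1CCOCC1)c1cc(OC)c(OCc2ccccc2)c(OC)c1 | intermediate
9 | 5-{2-[3-(benzyloxy)phenyl]ethyl}-3-methoxy-6-methylidenecyclohexa-2,4-dien-1-one (o-quinone methide) | C=C1C(=O)C=C(OC)C=C1CCc1cccc(OCc2ccccc2)c1 | intermediate (not isolated)
10 | 4-(2-[4-(benzyloxy)-3,5-dimethoxyphenyl]-5-{2-[3-(benzyloxy)phenyl]ethyl}-7-methoxy-3,4-dihydro-2H-chromen-2-yl)morpholine (racemic at C2) | COc1cc(CCc2cccc(OCc3ccccc3)c2)c2c(c1)OC(N1CCOCC1)(c1cc(OC)c(OCc3ccccc3)c(OC)c1)CC2 | intermediate (not isolated)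
11 | 2-[4-(benzyloxy)-3,5-dimethoxyphenyl]-5-{2-[3-(benzyloxy)phenyl]ethyl}-7-methoxy-4H-chromene | COc1cc(CCc2cccc(OCc3ccccc3)c2)c2c(c1)OC(c1cc(OC)c(OCc3ccccc3)c(OC)c1)=CC2 | intermediate
12 | isopinocampheyl(2,3-trans-2-[4-(benzyloxy)-3,5-dimethoxyphenyl]-5-{2-[3-(benzyloxy)phenyl]ethyl}-7-methoxy-3,4-dihydro-2H-chromen-3-yl)borane, C2/C3 arranged as in 13 | C[C@H]1[C@H](B[C@H]3Cc4c(CCc5cccc(OCc6ccccc6)c5)cc(OC)cc4O[C@@H]3c3cc(OC)c(OCc4ccccc4)c(OC)c3)C[C@@H]2C[C@H]1C2(C)C | intermediate (not isolated)
13 | (2R,3S)-2-[4-(benzyloxy)-3,5-dimethoxyphenyl]-5-{2-[3-(benzyloxy)phenyl]ethyl}-7-methoxy-3,4-dihydro-2H-chromen-3-ol | COc1cc(CCc2cccc(OCc3ccccc3)c2)c2c(c1)O[C@H](c1cc(OC)c(OCc3ccccc3)c(OC)c1)[C@@H](O)C2 | intermediate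
14 | (2R,3S)-2-(4-hydroxy-3,5-dimethoxyphenyl)-5-[2-(3-hydroxyphenyl)ethyl]-7-methoxy-3,4-dihydro-2H-chromen-3-ol | COc1cc(CCc2cccc(O)c2)c2c(c1)O[C@H](c1cc(OC)c(O)c(OC)c1)[C@@H](O)C2 | target

## Step count and risks

Total step count: 7. Longest linear sequence: 5 (steps 1, 2, 5, 6, 7; the branch 3, 4, 5, 6, 7 is equally long).

Steps most likely to fail:

**Step 5.** The quinone methide may be consumed by self-condensation, or the water it releases may hydrolyse the enamine faster than the cycloaddition runs. The 4H-chromene may also be oxidised by air or disproportionate if the acid stage is prolonged. The fallback sets out from 5 and 7 and returns at 11; it makes the C3–C4 bond by aldol condensation instead of cycloaddition. Alcohol 5 is oxidised with activated MnO2 (CH2Cl2, rt) to 2-{2-[3-(benzyloxy)phenyl]ethyl}-6-hydroxy-4-methoxybenzaldehyde F1. Claisen–Schmidt condensation of this aldehyde with ketone 7 (KOH, EtOH) should give (E)-1-[4-(benzyloxy)-3,5-dimethoxyphenyl]-3-(2-{2-[3-(benzyloxy)phenyl]ethyl}-6-hydroxy-4-methoxyphenyl)prop-2-en-1-one F2. Conjugate reduction of the enone double bond with catalytic [(Ph3P)CuH]6 and a silane, which leaves the benzyl ethers and the ketone, gives 1-[4-(benzyloxy)-3,5-dimethoxyphenyl]-3-(2-{2-[3-(benzyloxy)phenyl]ethyl}-6-hydroxy-4-methoxyphenyl)propan-1-one F3. Cyclodehydration of this hydroxy ketone (PPTS, toluene, water separator) closes ring C to 11.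

**Step 6.** The chiral borane may discriminate poorly between the two faces of this oxygen-substituted trisubstituted alkene, whose sense of induction rests on analogy. The β-aryloxy borane may also open ring C by elimination before it is oxidised. The fallback sets out from 11 and returns at 13; it replaces reagent control by resolution. Hydroboration with BH3·THF and alkaline H2O2, the known route from flav-2-enes to 2,3-trans-flavan-3-ols, gives 13 as the racemate, that is together with (2S,3R)-2-[4-(benzyloxy)-3,5-dimethoxyphenyl]-5-{2-[3-(benzyloxy)phenyl]ethyl}-7-methoxy-3,4-dihydro-2H-chromen-3-ol F4. Lipase-catalysed acylation (Burkholderia cepacia lipase, vinyl acetate, MTBE) should acetylate the (3R) enantiomer, as it does with trans-2-arylcycloalkanols, to give (2S,3R)-2-[4-(benzyloxy)-3,5-dimethoxyphenyl]-5-{2-[3-(benzyloxy)phenyl]ethyl}-7-methoxy-3,4-dihydro-2H-chromen-3-yl acetate F5. Unreacted 13 is separated from the acetate by chromatography.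

**Step 2.** The aluminium phenoxide of the product may lose the benzylic oxygen through a quinone methide and be reduced further to the o-cresol, and the electron-rich alcohol may oligomerise on work-up. The fallback sets out from 4 and returns at 5; it masks the phenol so that no quinone methide can form during the reduction. Silylation (TBSOTf, 2,6-lutidine, CH2Cl2) gives methyl 2-{2-[3-(benzyloxy)phenyl]ethyl}-6-[(tert-butyldimethylsilyl)oxy]-4-methoxybenzoate F6. DIBAL-H (CH2Cl2, −78 → 0 °C) reduces the ester to (2-{2-[3-(benzyloxy)phenyl]ethyl}-6-[(tert-butyldimethylsilyl)oxy]-4-methoxyphenyl)methanol F7. Buffered fluoride (TBAF, AcOH, THF, 0 °C) releases 5 just before use.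

Further compounds
F1 | step 5 | 2-{2-[3-(benzyloxy)phenyl]ethyl}-6-hydroxy-4-methoxybenzaldehyde | O=Cc1c(CCc2cccc(OCc3ccccc3)c2)cc(OC)cc1O
F2 | step 5 | (E)-1-[4-(benzyloxy)-3,5-dimethoxyphenyl]-3-(2-{2-[3-(benzyloxy)phenyl]ethyl}-6-hydroxy-4-methoxyphenyl)prop-2-en-1-one | O=C(/C=C/c1c(CCc2cccc(OCc3ccccc3)c2)cc(OC)cc1O)c1cc(OC)c(OCc2ccccc2)c(OC)c1
F3 | step 5 | 1-[4-(benzyloxy)-3,5-dimethoxyphenyl]-3-(2-{2-[3-(benzyloxy)phenyl]ethyl}-6-hydroxy-4-methoxyphenyl)propan-1-one | O=C(CCc1c(CCc2cccc(OCc3ccccc3)c2)cc(OC)cc1O)c1cc(OC)c(OCc2ccccc2)c(OC)c1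
F4 | step 6 | (2S,3R)-2-[4-(benzyloxy)-3,5-dimethoxyphenyl]-5-{2-[3-(benzyloxy)phenyl]ethyl}-7-methoxy-3,4-dihydro-2H-chromen-3-ol | COc1cc(CCc2cccc(OCc3ccccc3)c2)c2c(c1)O[C@@H](c1cc(OC)c(OCc3ccccc3)c(OC)c1)[C@H](O)C2
F5 | step 6 | (2S,3R)-2-[4-(benzyloxy)-3,5-dimethoxyphenyl]-5-{2-[3-(benzyloxy)phenyl]ethyl}-7-methoxy-3,4-dihydro-2H-chromen-3-yl acetate | COc1cc(CCc2cccc(OCc3ccccc3)c2)c2c(c1)O[C@@H](c1cc(OC)c(OCc3ccccc3)c(OC)c1)[C@H](OC(C)=O)C2
F6 | step 2 | methyl 2-{2-[3-(benzyloxy)phenyl]ethyl}-6-[(tert-butyldimethylsilyl)oxy]-4-methoxybenzoate | COC(=O)c1c(CCc2cccc(OCc3ccccc3)c2)cc(OC)cc1O[Si](C)(C)C(C)(C)C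
F7 | step 2 | (2-{2-[3-(benzyloxy)phenyl]ethyl}-6-[(tert-butyldimethylsilyl)oxy]-4-methoxyphenyl)methanol | OCc1c(CCc2cccc(OCc3ccccc3)c2)cc(OC)cc1O[Si](C)(C)C(C)(C)C
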